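**Retrosynthetic overview**
1. The strategy rests on the 3-substituted furan (ring O, C1, C2, C3, C4; C3 carries the chain through C5H2). It is closed last, at the C2=C3 bond, by ring-closing metathesis between the C3 methylidene and the vinyl group of an acrolein methyl acetal on the C4 oxygen (26), then aromatised by loss of methanol; fluoride finally frees C10–OH and C15–OH.
2. Acetal 26 comes from primary allylic alcohol 24 and methoxyallene. Alcohol 24 comes from a C9–C10 union of the allylbarium from chloride 7 with enal 18, followed by oxidation and CBS reduction (C10 S), silylation and selective primary desilylation.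
3. West piece 7 (C3–C9): methallyl alcohol dianion + prenyl bromide (C5–C6 bond), silylation, SeO2 oxidation of the E-methyl (C9–OH, C7=C8 E), Appel chlorination.
4. East piece 18 (C10–C19): geranyl acetate, SeO2 oxidation, Appel bromination, ethyl acetate enolate alkylation (C17–C18), Shi epoxidation (C15, C16), epoxy-acid lactonisation with inversion at C16, MnO2, silylation.
5. Ring order: γ-lactone (O–C16–C17–C18–C19) in step 9, furan in step 18.

Key step: step 18

Assumption: atoms are numbered O, C1, C2, C3, C4 round the furan and C5–C19 along the chain to the lactone carbonyl; 20 is carried as a mixture of C10 epimers and 26 as a mixture of acetal epimers, and both mixtures converge later (steps 13–14 and step 18).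

**Route**

Step 1
Reactants: 1 methallyl alcohol; 2 prenyl bromide
Product: 4 6-methyl-2-methylidenehept-5-en-1-ol, via dilithiated methallyl alcohol 3 (not isolated)
Conditions: n-BuLi (2.2 equiv), TMEDA, Et2O, 0 °C → rt; then 2, THF, −78 °C → rt; H2O
Reagents that add atoms: none
Why: Dianion alkylation: O–H and allylic C–H deprotonation gives the alkoxide-stabilised allyl anion, whose carbon terminus displaces the primary allylic bromide (SN2) to form C5–C6 and leave the C3 methylidene and the C4 hydroxymethyl group.

Step 2
Reactants: 4 6-methyl-2-methylidenehept-5-en-1-ol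
Product: 5 TBS ether of 4
Conditions: TBSCl, imidazole, DMF, rt
Reagents that add atoms: tert-butyldimethylsilyl chloride CC(C)(C)[Si](C)(C)Cl
Why: Standard silylation of a primary alcohol, masking the C4 oxygen through the oxidation, organometallic and reduction steps.

Step 3
Reactants: 5 TBS ether of 4
Product: 6 (2E)-6-[(TBS-oxy)methyl]-2-methylhepta-2,6-dien-1-ol
Conditions: SeO2 (0.3 equiv), t-BuOOH, CH2Cl2, 0 °C → rt
Reagents that add atoms: selenium dioxide O=[Se]=O (oxygen donor, regenerated by tert-butyl hydroperoxide CC(C)(C)OO)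
Why: SeO2 allylic oxidation (Riley-type ene reaction then [2,3]-sigmatropic shift) should attack the electron-richer trisubstituted alkene at its E-methyl group, giving the (E)-allylic alcohol at C9 and fixing the C7=C8 geometry, while the oxygen-deactivated 1,1-disubstituted alkene is left alone.

Step 4
Reactants: 6 (2E)-allylic alcohol
Product: 7 (E)-allylic chloride, tert-butyl{[(5E)-7-chloro-6-methyl-2-methylidenehept-5-en-1-yl]oxy}dimethylsilane
Conditions: PPh3, CCl4, 60 °C
Reagents that add atoms: carbon tetrachloride ClC(Cl)(Cl)Cl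
Why: Appel chlorination replaces the primary allylic hydroxyl by chloride through SN2 at C9 without allylic transposition and under neutral conditions that the silyl ether tolerates.

Step 5
Reactants: 8 geranyl acetate
Product: 9 (2E,6E)-8-hydroxy-3,7-dimethylocta-2,6-dien-1-yl acetate
Conditions: SeO2 (0.3 equiv), t-BuOOH, CH2Cl2, 0 °C → rt
Reagents that add atoms: selenium dioxide O=[Se]=O (oxygen donor, regenerated by tert-butyl hydroperoxide CC(C)(C)OO)
Why: The same SeO2 allylic oxidation is selective for the E-methyl of the terminal trisubstituted alkene, because the alkene next to the acetoxymethyl group is deactivated; the oxidised methyl becomes C17.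

Step 6
Reactants: 9 hydroxy acetate
Product: 10 (2E,6E)-8-bromo-3,7-dimethylocta-2,6-dien-1-yl acetate
Conditions: CBr4, PPh3, CH2Cl2, 0 °C
Reagents that add atoms: carbon tetrabromide BrC(Br)(Br)Br
Why: Appel bromination of the primary allylic alcohol proceeds by SN2 with retention of the alkene geometry and leaves the acetate untouched.

Step 7
Reactants: 10 allylic bromide; 11 ethyl acetate
Product: 13 ethyl (4E,8E)-10-acetoxy-4,8-dimethyldeca-4,8-dienoate, via lithium enolate of ethyl acetate 12 (not isolated)
Conditions: LiN(iPr)2, THF, −78 °C; then 10, DMPU, −78 → −40 °C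
Reagents that add atoms: none
Why: Ester enolate alkylation (SN2 at the primary allylic bromide) forms C17–C18; at −78 °C displacement of the allylic bromide should outrun Claisen-type attack on the acetate.

Step 8
Reactants: 13 dienoate
Product: 14 ethyl 3-{(2R,3R)-3-[(3E)-5-acetoxy-3-methylpent-3-en-1-yl]-2-methyloxiran-2-yl}propanoate
Conditions: D-fructose-derived Shi ketone (0.3 equiv), KHSO5 (as Oxone), K2CO3, Bu4NHSO4, Na2B4O7/Na2EDTA buffer, MeCN–dimethoxymethane–H2O, 0 °C
Reagents that add atoms: potassium peroxymonosulfate [K+].[O-]S(=O)(=O)OO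
Why: Shi epoxidation (chiral dioxirane, spiro transition state) should pick the electron-richer C15=C16 alkene over the acetate-deactivated C11=C12 alkene and deliver oxygen to the face that this ketone selects in E-trisubstituted alkenes, setting the (15R,16R)-epoxide.

Step 9
Reactants: 14 epoxy diester
Product: 16 (5S)-5-[(1R,4E)-1,6-dihydroxy-4-methylhex-4-en-1-yl]-5-methyloxolan-2-one, via epoxy hydroxy acid 15 (not isolated)
Conditions: LiOH, THF/MeOH/H2O, 0 °C → rt; then 1 M HCl to pH 3, rt
Reagents that add atoms: lithium hydroxide [Li+].[OH-]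
Why: Saponification of both esters followed by acidification triggers epoxy-acid lactonisation: the carboxyl group opens the protonated epoxide 5-exo at the tertiary C16 with inversion (16R to 16S), closing the γ-lactone and leaving the epoxide oxygen as the (15R) hydroxyl.

Step 10
Reactants: 16 lactone diol
Product: 17 (2E,6R)-6-hydroxy-3-methyl-6-[(2S)-2-methyl-5-oxooxolan-2-yl]hex-2-enal
Conditions: MnO2 (excess), CH2Cl2, rt
Reagents that add atoms: none
Why: MnO2 oxidation is selective for the primary allylic alcohol at C10 over the saturated secondary C15 hydroxyl and does not isomerise the E-enal.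

Step 11
Reactants: 17 hydroxy enal
Product: 18 C15 TBS ether of 17
Conditions: TBSOTf, 2,6-lutidine, CH2Cl2, −78 °C
Reagents that add atoms: tert-butyldimethylsilyl triflate CC(C)(C)[Si](C)(C)OS(=O)(=O)C(F)(F)F
Why: Silyl triflate silylation is needed for the hindered C15 hydroxyl next to the quaternary C16, and at −78 °C the weak base should not dienolise the enal.

Step 12
Reactants: 7 allylic chloride; 18 enal
Product: 20 coupled alcohol, C4 and C15 TBS ethers, 10-hydroxy (10RS,15R,16S; 7E,11E), via allylbarium chloride 19 (not isolated)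
Conditions: Li, biphenyl, BaI2, THF, rt (zerovalent Rieke barium); 7, −78 °C; then 18, −78 °C; H2O
Reagents that add atoms: none
Why: α-Selective carbonyl allylation with an allylbarium reagent (Barbier-type): the allylbarium should add 1,2 to the enal through its unsubstituted C9 terminus with retention of the C7=C8 E geometry, forming C9–C10 faster than it attacks the lactone; C10 is not controlled here and is set in steps 13 and 14.

Step 13
Reactants: 20 epimeric alcohols
Product: 21 C10 ketone (15R,16S; 7E,11E)
Conditions: MnO2 (excess), CH2Cl2, rt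
Reagents that add atoms: none
Why: Neutral MnO2 oxidation of the secondary allylic alcohol gives the enone without acid or base that could move the skipped C7=C8 alkene into conjugation.

Step 14
Reactants: 21 ketone
Product: 22 (10S,15R,16S)-10-alcohol, C4 and C15 TBS ethers
Conditions: (R)-2-methyl-CBS-oxazaborolidine (0.5 equiv), catecholborane, toluene, −78 °C; H2O
Reagents that add atoms: none
Why: Corey–Bakshi–Shibata reduction: with the conjugated C11=C12 alkenyl group as the large substituent and the C9 methylene as the small one, the (R)-oxazaborolidine should deliver hydride to give the (10S)-allylic alcohol, and catecholborane at −78 °C leaves the lactone and the alkenes untouched.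

Step 15
Reactants: 22 (10S)-alcohol
Product: 23 tris-TBS ether (C4, C10, C15)
Conditions: TBSCl, imidazole, DMF, rt
Reagents that add atoms: tert-butyldimethylsilyl chloride CC(C)(C)[Si](C)(C)Cl
Why: Standard silylation of the secondary allylic C10 hydroxyl under non-ionising basic conditions.

Step 16
Reactants: 23 tris-TBS ether
Product: 24 primary allylic alcohol (C4–OH), C10 and C15 TBS ethers
Conditions: HF·pyridine, pyridine, THF, 0 °C
Reagents that add atoms: none
Why: Selective desilylation: buffered HF·pyridine should cleave the unhindered primary silyl ether much faster than the two secondary ones, the C15 ether being shielded further by the quaternary C16.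

Step 17
Reactants: 24 primary allylic alcohol; 25 methoxyallene
Product: 26 acrolein methyl acetal diene (10S,15R,16S; acetal epimers)
Conditions: Pd(OAc)2 (5 mol %), Ph2P(CH2)3PPh2, Et3N, MeCN, rt
Reagents that add atoms: none
Why: Palladium-catalysed hydroalkoxylation of an alkoxyallene: the zerovalent palladium formed in situ gives a methoxy-substituted π-allyl complex that the primary alcohol captures at the oxygen-bearing terminus, so the mixed acetal is made under basic conditions that spare the silyl ethers and the lactone.

Step 18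
Reactants: 26 acrolein acetal diene
Product: 28 bis-TBS derivative of the target, via methoxydihydrofuran 27 (not isolated)
Conditions: second-generation Grubbs catalyst (H2IMes)(PCy3)Cl2Ru=CHPh (5–10 mol %), CH2Cl2, 40 °C; then PPTS (cat.), rt
Reagents that add atoms: none
Why: The ruthenium alkylidene should load on the monosubstituted vinyl group of the acetal and close onto the C3 methylidene by [2+2] cycloaddition and cycloreversion, expelling ethene and forming the C2=C3 bond of 2-methoxy-2,5-dihydrofuran 27; mild acid then ionises the C1–OMe bond and loss of a C4 proton gives the aromatic furan. The closest known reaction type is ring-closing metathesis of allyl acrolein-acetal ethers followed by acid aromatisation to furans. The ring closes by olefin metathesis as a five-membered ring at a carbon–carbon double bond, not at oxygen. No stereocentre is created, and the two acetal epimers converge on one furan. The step needs reaction of the two terminal alkenes only: the trisubstituted C7=C8 and C11=C12 alkenes are sterically shielded and could only close eight-membered or larger rings with the acetal-derived carbene. The acid is kept to catalytic PPTS in an aprotic solvent so that the allylic C10 silyl ether and the new furan survive.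

Step 19
Reactants: 28 bis-TBS derivative of the target
Product: 29 target
Conditions: Bu4NF, AcOH, THF, rt → 40 °C
Reagents that add atoms: none
Why: Fluoride-mediated desilylation removes both secondary silyl ethers, with acetic acid buffering the alkoxides so that the C15 oxygen does not translactonise and the furan sees no strong acid.

**Compound list**
1 | methallyl alcohol (2-methylprop-2-en-1-ol) | C=C(C)CO | starting material
2 | prenyl bromide (1-bromo-3-methylbut-2-ene) | CC(C)=CCBr | starting material
3 | dilithiated methallyl alcohol | [Li]CC(=C)CO[Li] | intermediate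
4 | 6-methyl-2-methylidenehept-5-en-1-ol | C=C(CO)CCC=C(C)C | intermediate
5 | tert-butyl(dimethyl)[(6-methyl-2-methylidenehept-5-en-1-yl)oxy]silane | C=C(CO[Si](C)(C)C(C)(C)C)CCC=C(C)C | intermediate
6 | (2E)-6-[(TBS-oxy)methyl]-2-methylhepta-2,6-dien-1-ol | C=C(CO[Si](C)(C)C(C)(C)C)CC/C=C(\C)CO | intermediate
7 | tert-butyl{[(5E)-7-chloro-6-methyl-2-methylidenehept-5-en-1-yl]oxy}dimethylsilane | C=C(CO[Si](C)(C)C(C)(C)C)CC/C=C(\C)CCl | intermediate
8 | geranyl acetate | CC(C)=CCC/C(C)=C/COC(C)=O | starting material
9 | (2E,6E)-8-hydroxy-3,7-dimethylocta-2,6-dien-1-yl acetate | OC/C(C)=C/CC/C(C)=C/COC(C)=O | intermediate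
10 | (2E,6E)-8-bromo-3,7-dimethylocta-2,6-dien-1-yl acetate | BrC/C(C)=C/CC/C(C)=C/COC(C)=O | intermediate
11 | ethyl acetate | CCOC(C)=O | starting material
12 | lithium enolate of ethyl acetate | C=C(O[Li])OCC | intermediate
13 | ethyl (4E,8E)-10-acetoxy-4,8-dimethyldeca-4,8-dienoate | CCOC(=O)CC/C(C)=C/CC/C(C)=C/COC(C)=O | intermediate
14 | ethyl 3-{(2R,3R)-3-[(3E)-5-acetoxy-3-methylpent-3-en-1-yl]-2-methyloxiran-2-yl}propanoate | CCOC(=O)CC[C@@]1(C)O[C@@H]1CC/C(C)=C/COC(C)=O | intermediate
15 | 3-{(2R,3R)-3-[(3E)-5-hydroxy-3-methylpent-3-en-1-yl]-2-methyloxiran-2-yl}propanoic acid | OC(=O)CC[C@@]1(C)O[C@@H]1CC/C(C)=C/CO | intermediate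
16 | (5S)-5-[(1R,4E)-1,6-dihydroxy-4-methylhex-4-en-1-yl]-5-methyloxolan-2-one | C/C(=C\CO)CC[C@@H](O)[C@]1(C)CCC(=O)O1 | intermediate
17 | (2E,6R)-6-hydroxy-3-methyl-6-[(2S)-2-methyl-5-oxooxolan-2-yl]hex-2-enal | C/C(=C\C=O)CC[C@@H](O)[C@]1(C)CCC(=O)O1 | intermediate
18 | (2E,6R)-6-(TBS-oxy)-3-methyl-6-[(2S)-2-methyl-5-oxooxolan-2-yl]hex-2-enal | C/C(=C\C=O)CC[C@@H](O[Si](C)(C)C(C)(C)C)[C@]1(C)CCC(=O)O1 | intermediate
19 | allylbarium chloride from 7 | Cl[Ba]C/C(C)=C/CCC(=C)CO[Si](C)(C)C(C)(C)C | intermediate
20 | coupled alcohol, C4 and C15 TBS ethers, 10-hydroxy (10RS,15R,16S; 7E,11E) | C/C(=C\C(O)C/C(C)=C/CCC(=C)CO[Si](C)(C)C(C)(C)C)CC[C@@H](O[Si](C)(C)C(C)(C)C)[C@]1(C)CCC(=O)O1 | intermediate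
21 | C10 ketone, C4 and C15 TBS ethers (15R,16S; 7E,11E) | C/C(=C\C(=O)C/C(C)=C/CCC(=C)CO[Si](C)(C)C(C)(C)C)CC[C@@H](O[Si](C)(C)C(C)(C)C)[C@]1(C)CCC(=O)O1 | intermediate
22 | (10S,15R,16S)-10-alcohol, C4 and C15 TBS ethers | C/C(=C\[C@@H](O)C/C(C)=C/CCC(=C)CO[Si](C)(C)C(C)(C)C)CC[C@@H](O[Si](C)(C)C(C)(C)C)[C@]1(C)CCC(=O)O1 | intermediate
23 | tris-TBS ether (C4, C10, C15; 10S,15R,16S) | C/C(=C\[C@@H](O[Si](C)(C)C(C)(C)C)C/C(C)=C/CCC(=C)CO[Si](C)(C)C(C)(C)C)CC[C@@H](O[Si](C)(C)C(C)(C)C)[C@]1(C)CCC(=O)O1 | intermediate
24 | primary allylic alcohol (C4–OH), C10 and C15 TBS ethers (10S,15R,16S) | C/C(=C\[C@@H](O[Si](C)(C)C(C)(C)C)C/C(C)=C/CCC(=C)CO)CC[C@@H](O[Si](C)(C)C(C)(C)C)[C@]1(C)CCC(=O)O1 | intermediate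
25 | methoxyallene (1-methoxypropa-1,2-diene) | COC=C=C | starting material
26 | bis-TBS acrolein methyl acetal diene (10S,15R,16S; acetal epimers) | C/C(=C\[C@@H](O[Si](C)(C)C(C)(C)C)C/C(C)=C/CCC(=C)COC(OC)C=C)CC[C@@H](O[Si](C)(C)C(C)(C)C)[C@]1(C)CCC(=O)O1 | intermediate
27 | bis-TBS 2-methoxy-2,5-dihydrofuran (acetal epimers) | C/C(=C\[C@@H](O[Si](C)(C)C(C)(C)C)C/C(C)=C/CCC1=CC(OC)OC1)CC[C@@H](O[Si](C)(C)C(C)(C)C)[C@]1(C)CCC(=O)O1 | intermediate
28 | bis-TBS derivative of the target | C/C(=C\[C@@H](O[Si](C)(C)C(C)(C)C)C/C(C)=C/CCc1ccoc1)CC[C@@H](O[Si](C)(C)C(C)(C)C)[C@]1(C)CCC(=O)O1 | intermediate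
29 | target | C/C(=C\[C@@H](O)C/C(C)=C/CCc1ccoc1)CC[C@@H](O)[C@]1(C)CCC(=O)O1 | target

**Step count**
Total: 19 steps. Longest linear sequence: 15 steps (steps 5–19, from geranyl acetate); the west piece takes 4 steps (steps 1–4).

**Steps most likely to fail**

Step 12. The allylbarium may lose its α-selectivity (attack through C7 giving the branched alcohol), undergo Wurtz-type homocoupling, or attack the lactone. The fallback sets out from 7 and 18 and returns at 21. Chloride 7 with NaSO2Ph in DMF should give the allylic phenyl sulfone F1. Its lithio derivative (n-BuLi, THF, −78 °C), which reacts at the sulfonyl-bearing carbon, is added to enal 18 to give the β-hydroxy sulfone F2. Dess–Martin periodinane oxidation gives the β-keto sulfone F3, and reductive desulfonylation with SmI2 in THF/MeOH at −78 °C, with protonation of the enolate at C9, delivers ketone 21.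

Step 18. The ruthenium alkylidene may decompose on the acetal, the acid-labile acetal may be lost before ring closure, or the acid step may cleave the allylic C10 silyl ether. The fallback sets out from 24 and returns at 28. Acylation with acryloyl chloride and i-Pr2NEt gives the acrylate F4. Ring-closing metathesis with the second-generation Grubbs catalyst in toluene at 80 °C gives the butenolide F5. Reduction with excess i-Bu2AlH at −78 °C and a mildly acidic work-up converts the unsaturated lactol into the furan by loss of water and leaves the saturated lactone as its lactol, furan lactol F6. Fétizon oxidation (Ag2CO3 on Celite, toluene, reflux) restores the γ-lactone and gives 28.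

Step 14. Hydride delivery to 21 may show poor facial discrimination, or the C7=C8 alkene of 21 may migrate into conjugation before reduction. The fallback sets out from 20 and returns at 22, avoiding the ketone. The epimer mixture 20 is submitted to a Sharpless kinetic resolution (Ti(OiPr)4, D-(−)-diisopropyl tartrate, t-BuOOH, 4 Å sieves, CH2Cl2, −20 °C) run past half conversion, because the C12 methyl cis to the carbinol lowers the rate ratio. The (10R)-epimer should be consumed as the epoxy alcohol F7, and the (10S)-alcohol 22 is recovered at the cost of half the material.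

**Further compounds**
F1 | step 12 | allylic phenyl sulfone from 7 | O=S(=O)(C/C(C)=C/CCC(=C)CO[Si](C)(C)C(C)(C)C)c1ccccc1
F2 | step 12 | β-hydroxy sulfone (C9 and C10 epimers) | C/C(=C\C(O)C(/C(C)=C/CCC(=C)CO[Si](C)(C)C(C)(C)C)S(=O)(=O)c1ccccc1)CC[C@@H](O[Si](C)(C)C(C)(C)C)[C@]1(C)CCC(=O)O1
F3 | step 12 | β-keto sulfone (C9 epimers) | C/C(=C\C(=O)C(/C(C)=C/CCC(=C)CO[Si](C)(C)C(C)(C)C)S(=O)(=O)c1ccccc1)CC[C@@H](O[Si](C)(C)C(C)(C)C)[C@]1(C)CCC(=O)O1
F4 | step 18 | acrylate of 24 | C/C(=C\[C@@H](O[Si](C)(C)C(C)(C)C)C/C(C)=C/CCC(=C)COC(=O)C=C)CC[C@@H](O[Si](C)(C)C(C)(C)C)[C@]1(C)CCC(=O)O1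
F5 | step 18 | bis-TBS butenolide (4-substituted furan-2(5H)-one) | C/C(=C\[C@@H](O[Si](C)(C)C(C)(C)C)C/C(C)=C/CCC1=CC(=O)OC1)CC[C@@H](O[Si](C)(C)C(C)(C)C)[C@]1(C)CCC(=O)O1
F6 | step 18 | bis-TBS furan lactol (C19 hemiacetal, anomers) | C/C(=C\[C@@H](O[Si](C)(C)C(C)(C)C)C/C(C)=C/CCc1ccoc1)CC[C@@H](O[Si](C)(C)C(C)(C)C)[C@]1(C)CCC(O)O1
F7 | step 14 | (10R,11S,12S)-11,12-epoxy-10-alcohol from the (10R)-epimer of 20 | C[C@@]1(CC[C@@H](O[Si](C)(C)C(C)(C)C)[C@]2(C)CCC(=O)O2)O[C@H]1[C@H](O)C/C(C)=C/CCC(=C)CO[Si](C)(C)C(C)(C)C
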